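**Retrosynthetic overview**
- The target lactol is released last by neutral hydrogenolysis of an (R)-configured benzyl acetal that also carries the benzyl-protected CH2OH; no bond to the stereocentre is touched.
- The γ-lactone ring and the stereocentre come from a bromo-aldehyde depsidone by an enantioselective carbonylative acetal-lactonisation with benzyl alcohol (C–O bond formation fixes the acetal carbon).
- The seven-membered dioxepinone ring comes from a bromo-depside by intramolecular Ullmann C–O coupling (diaryl ether).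
- The depside ester joins the ring A acid (from methyl β-orcinolcarboxylate) to a symmetric 2,6-dibromo-3,5-dihydroxy-4-(benzyloxymethyl)benzaldehyde (from 3,5-dihydroxybenzaldehyde); the symmetry removes all regiochemical questions on ring B.
- Ring order: rings A and B are bought as benzenes; the central dioxepinone ring is closed first (ester, then ether); the lactone ring is closed last.

Assumption: the hemiacetal carbon is the only stereocentre and is (R) by CIP; because a free 3-hydroxyphthalide can epimerise through its ring-opened formyl acid in protic or basic media, the centre is built as a stable benzyl acetal and released only in the last, neutral step.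

**Step 1**
Reactants: 1 methyl 2,4-dihydroxy-3,6-dimethylbenzoate
Product: 3 2-hydroxy-4-methoxy-3,6-dimethylbenzoic acid, via methyl 2-hydroxy-4-methoxy-3,6-dimethylbenzoate 2 (not isolated)
Conditions: MeI (1.05 equiv), K2CO3 (1.2 equiv), DMSO, 20 °C; then KOH (6 equiv), H2O, 90 °C; then 1 M HCl, 0 °C
Reagents that add atoms: iodomethane (CI); potassium hydroxide ([K+].[OH-])
Why: Williamson methylation takes only the 4-OH because the 2-OH is hydrogen-bonded to the ester, and the hindered ester is then saponified in hot aqueous DMSO and acidified cold to avoid decarboxylation.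

**Step 2**
Reactants: 4 3,5-dihydroxybenzaldehyde
Product: 5 3,5-bis(methoxymethoxy)benzaldehyde
Conditions: MOMCl (2.5 equiv), iPr2NEt (3 equiv), CH2Cl2, 0 °C to rt
Reagents that add atoms: chloromethyl methyl ether (COCCl)
Why: Standard O-alkylation of both phenols gives MOM ethers, which are strong directing groups for the next lithiation and are removable with mild acid.

**Step 3**
Reactants: 5 3,5-bis(methoxymethoxy)benzaldehyde
Product: 9 4-[(benzyloxy)methyl]-3,5-bis(methoxymethoxy)benzaldehyde, via lithium α-amino alkoxide 6 (not isolated), via 4-lithio α-amino alkoxide 7 (not isolated), via alkylated α-amino alkoxide 8 (not isolated)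
Conditions: N-methylpiperazine (1.15 equiv), n-BuLi (1.1 equiv), THF, −20 °C; then n-BuLi (1.3 equiv), −20 to 0 °C; then BnOCH2Cl (1.5 equiv), −78 °C to rt; aq NH4Cl
Reagents that add atoms: benzyl chloromethyl ether (ClCOCc1ccccc1)
Why: Comins-type in situ protection of the aldehyde as a weakly directing α-amino alkoxide lets directed ortho-metalation occur at the carbon flanked by both MOM ethers, and the aryllithium is alkylated by the chloromethyl ether to install the CH2OH carbon already benzyl-protected.

**Step 4**
Reactants: 9 4-[(benzyloxy)methyl]-3,5-bis(methoxymethoxy)benzaldehyde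
Product: 11 4-[(benzyloxy)methyl]-2,6-dibromo-3,5-dihydroxybenzaldehyde, via dibromo bis(methoxymethyl) ether 10 (not isolated)
Conditions: NBS (2.1 equiv), MeCN, 0 °C to rt, dark; then MeOH, conc. HCl (cat.), 40 °C
Reagents that add atoms: N-bromosuccinimide (O=C1CCC(=O)N1Br)
Why: Electrophilic aromatic bromination can only go to the two equivalent free positions (each ortho/para to a MOM ether); brominating before the acidic MOM cleavage avoids ipso-bromodealkylation of a free 2,6-dihydroxybenzyl ether.

**Step 5**
Reactants: 3 2-hydroxy-4-methoxy-3,6-dimethylbenzoic acid; 11 4-[(benzyloxy)methyl]-2,6-dibromo-3,5-dihydroxybenzaldehyde (2 equiv, excess recovered)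
Product: 12 2-[(benzyloxy)methyl]-4,6-dibromo-5-formyl-3-hydroxyphenyl 2-hydroxy-4-methoxy-3,6-dimethylbenzoate
Conditions: TFAA (3 equiv), toluene, 0 °C to rt
Reagents that add atoms: none
Why: Mixed-anhydride esterification (trifluoroacetic anhydride method for depsides) goes through the linear acylium ion of the electron-rich, hindered acid, whose own 2-OH is protected by hydrogen bonding; the two phenols of 11 are equivalent, so only mono- versus bis-acylation has to be controlled by the excess of 11.

**Step 6**
Reactants: 12 2-[(benzyloxy)methyl]-4,6-dibromo-5-formyl-3-hydroxyphenyl 2-hydroxy-4-methoxy-3,6-dimethylbenzoate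
Product: 13 9-[(benzyloxy)methyl]-7-bromo-8-hydroxy-3-methoxy-1,4-dimethyl-11-oxo-11H-dibenzo[b,e][1,4]dioxepine-6-carbaldehyde
Conditions: CuI (20 mol %), picolinic acid (40 mol %), K3PO4 (3 equiv), DMSO (0.01 M), 80 °C
Reagents that add atoms: none
Why: Intramolecular Ullmann-type C–O coupling closes the seven-membered ring because the ring A phenoxide can reach only the bromide ortho to the ester oxygen, that bromide is activated by the ortho formyl group, and the ester-bearing carbon (meta to the aldehyde) is not activated for a competing Smiles rearrangement.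

**Step 7**
Reactants: 13 9-[(benzyloxy)methyl]-7-bromo-8-hydroxy-3-methoxy-1,4-dimethyl-11-oxo-11H-dibenzo[b,e][1,4]dioxepine-6-carbaldehyde
Product: 14 (1R)-1-(benzyloxy)-5-[(benzyloxy)methyl]-4-hydroxy-10-methoxy-8,11-dimethyl-1H,7H-2,6,12-trioxabenzo[5,6]cyclohepta[1,2-e]indene-3,7-dione
Conditions: Pd(OAc)2 (5 mol %), (R)- or (S)-DTBM-SEGPHOS (6 mol %, antipode fixed by a first screen), CO (1 atm), BnOH (1.5 equiv), Cy2NMe (2.5 equiv), 4 Å MS, toluene, 60 °C
Reagents that add atoms: carbon monoxide ([C-]#[O+]); benzyl alcohol (OCc1ccccc1)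
Why: Proposed new method: zerovalent palladium (formed from Pd(OAc)2 and the bisphosphine under CO) inserts into the C–Br bond next to the formyl group and takes up CO to give an aroyl complex of divalent palladium, while benzyl alcohol adds reversibly (amine-catalysed) to the neighbouring aldehyde so that the two hemiacetal epimers interconvert fast; their alkoxides bind palladium as diastereomeric six-membered acyl(alkoxo) chelates and C(acyl)–O reductive elimination from the matched chelate is faster (Curtin–Hammett dynamic kinetic resolution), which closes the lactone and fixes the acetal carbon as (R), and the O,O-acetal product cannot reopen under these weakly basic conditions so the ee is kept; the closest known reaction types are the racemic palladium-catalysed carbonylative cyclisation of 2-halobenzaldehydes with alcohols or amines to 3-substituted phthalides and isoindolinones, and the acylative dynamic kinetic resolution of 3-hydroxyphthalides, with no enantioselective carbonylative version known.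

**Step 8**
Reactants: 14 (1R)-1-(benzyloxy)-5-[(benzyloxy)methyl]-4-hydroxy-10-methoxy-8,11-dimethyl-1H,7H-2,6,12-trioxabenzo[5,6]cyclohepta[1,2-e]indene-3,7-dione
Product: 15 (1R)-1,4-dihydroxy-5-(hydroxymethyl)-10-methoxy-8,11-dimethyl-1H,7H-2,6,12-trioxabenzo[5,6]cyclohepta[1,2-e]indene-3,7-dione
Conditions: H2 (1 atm), Pd/C (10 wt %), dry EtOAc, 0 °C to rt, stopped after 2 equiv H2; cold filtration, product kept neutral, dry and cold
Reagents that add atoms: none
Why: Hydrogenolysis cleaves the two PhCH2–O bonds (benzyl acetal, as for a benzyl glycoside, and the benzyl ether) on the unhindered phenyl side while the hexasubstituted ring B cannot lie flat on the metal, so no bond to the acetal carbon breaks and the (R) lactol is released with retention under neutral aprotic conditions.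

**Compound list**
1 | methyl 2,4-dihydroxy-3,6-dimethylbenzoate (methyl β-orcinolcarboxylate) | COC(=O)c1c(C)cc(O)c(C)c1O | starting material
2 | methyl 2-hydroxy-4-methoxy-3,6-dimethylbenzoate | COC(=O)c1c(C)cc(OC)c(C)c1O | intermediate (not isolated)
3 | 2-hydroxy-4-methoxy-3,6-dimethylbenzoic acid | OC(=O)c1c(C)cc(OC)c(C)c1O | intermediate
4 | 3,5-dihydroxybenzaldehyde | O=Cc1cc(O)cc(O)c1 | starting material
5 | 3,5-bis(methoxymethoxy)benzaldehyde | O=Cc1cc(OCOC)cc(OCOC)c1 | intermediate
6 | lithium [3,5-bis(methoxymethoxy)phenyl](4-methylpiperazin-1-yl)methanolate | [Li+].[O-]C(N1CCN(C)CC1)c1cc(OCOC)cc(OCOC)c1 | intermediate (not isolated)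
7 | lithium [4-lithio-3,5-bis(methoxymethoxy)phenyl](4-methylpiperazin-1-yl)methanolate | [Li+].[O-]C(N1CCN(C)CC1)c1cc(OCOC)c([Li])c(OCOC)c1 | intermediate (not isolated)
8 | lithium {4-[(benzyloxy)methyl]-3,5-bis(methoxymethoxy)phenyl}(4-methylpiperazin-1-yl)methanolate | [Li+].[O-]C(N1CCN(C)CC1)c1cc(OCOC)c(COCc2ccccc2)c(OCOC)c1 | intermediate (not isolated)
9 | 4-[(benzyloxy)methyl]-3,5-bis(methoxymethoxy)benzaldehyde | O=Cc1cc(OCOC)c(COCc2ccccc2)c(OCOC)c1 | intermediate
10 | 4-[(benzyloxy)methyl]-2,6-dibromo-3,5-bis(methoxymethoxy)benzaldehyde | O=Cc1c(Br)c(OCOC)c(COCc2ccccc2)c(OCOC)c1Br | intermediate (not isolated)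
11 | 4-[(benzyloxy)methyl]-2,6-dibromo-3,5-dihydroxybenzaldehyde | O=Cc1c(Br)c(O)c(COCc2ccccc2)c(O)c1Br | intermediate
12 | 2-[(benzyloxy)methyl]-4,6-dibromo-5-formyl-3-hydroxyphenyl 2-hydroxy-4-methoxy-3,6-dimethylbenzoate | COc1cc(C)c(C(=O)Oc2c(Br)c(C=O)c(Br)c(O)c2COCc2ccccc2)c(O)c1C | intermediate
13 | 9-[(benzyloxy)methyl]-7-bromo-8-hydroxy-3-methoxy-1,4-dimethyl-11-oxo-11H-dibenzo[b,e][1,4]dioxepine-6-carbaldehyde | COc1cc(C)c2c(c1C)Oc1c(C=O)c(Br)c(O)c(COCc3ccccc3)c1OC2=O | intermediate
14 | (1R)-1-(benzyloxy)-5-[(benzyloxy)methyl]-4-hydroxy-10-methoxy-8,11-dimethyl-1H,7H-2,6,12-trioxabenzo[5,6]cyclohepta[1,2-e]indene-3,7-dione (the target with both the lactol OH and the CH2OH as benzyl ethers) | COc1cc(C)c2c(c1C)Oc1c(c(COCc4ccccc4)c(O)c3c1[C@H](OCc4ccccc4)OC3=O)OC2=O | intermediate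
15 | (1R)-1,4-dihydroxy-5-(hydroxymethyl)-10-methoxy-8,11-dimethyl-1H,7H-2,6,12-trioxabenzo[5,6]cyclohepta[1,2-e]indene-3,7-dione | COc1cc(C)c2c(c1C)Oc1c(c(CO)c(O)c3c1[C@H](O)OC3=O)OC2=O | target

**Step count and risks**
Total steps: 8. Longest linear sequence: 7 (steps 2 to 8, from 4); step 1 is the only side branch.

Most likely to fail:

Step 7 (the new carbonylative acetal-lactonisation). It may give low ee, the open-chain benzyl ester, or benzyl-alcohol opening of the depsidone. Fallback with known chemistry, from 13 back to the route at 15: hydroxycarbonylation of 13 (Pd(OAc)2, Xantphos, CO 1 atm, H2O, Et3N, dioxane, 80 °C) gives, after spontaneous ring closure of the formyl acid, the racemic lactol rac-5-[(benzyloxy)methyl]-1,4-dihydroxy-10-methoxy-8,11-dimethyl-1H,7H-2,6,12-trioxabenzo[5,6]cyclohepta[1,2-e]indene-3,7-dione F5. Acid-catalysed pseudo-ester formation with (S)-1-phenylethanol (PPTS, toluene, 4 Å MS, 60 °C) gives two diastereomeric acetals: (1R)-5-[(benzyloxy)methyl]-4-hydroxy-10-methoxy-8,11-dimethyl-1-[(1S)-1-phenylethoxy]-1H,7H-2,6,12-trioxabenzo[5,6]cyclohepta[1,2-e]indene-3,7-dione F6 and its (1S) epimer (1S)-5-[(benzyloxy)methyl]-4-hydroxy-10-methoxy-8,11-dimethyl-1-[(1S)-1-phenylethoxy]-1H,7H-2,6,12-trioxabenzo[5,6]cyclohepta[1,2-e]indene-3,7-dione F7. They are separated by chromatography or crystallisation, with configuration assigned by X-ray; F7 is re-equilibrated under the same acid conditions and recycled. Hydrogenolysis of F6 (H2, Pd/C, EtOAc) removes the 1-phenylethyl and benzyl groups and gives 15.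

Step 6 (intramolecular Ullmann closure). The free ring B phenoxide deactivates the bromide, and the depside ester may be cleaved or migrate under base. Fallback, ether first and lactone second, from 3 and 10 (10 isolated by stopping step 4 before the acid treatment) back to the route at 13: 3 is converted into tert-butyl 2-hydroxy-4-methoxy-3,6-dimethylbenzoate F2 (Me2NCH(OtBu)2, toluene, 80 °C). Intermolecular Ullmann coupling of F2 with 10 (CuI, picolinic acid, K3PO4, DMSO, 90 °C) gives tert-butyl 2-{3-[(benzyloxy)methyl]-5-bromo-6-formyl-2,4-bis(methoxymethoxy)phenoxy}-4-methoxy-3,6-dimethylbenzoate F3; the bromide is formyl-activated, the MOM ethers prevent self-coupling, and the first aryloxy group deactivates the second bromide. TFA–H2O–CH2Cl2 at rt removes the tert-butyl ester and both MOM ethers to give 2-{3-[(benzyloxy)methyl]-5-bromo-6-formyl-2,4-dihydroxyphenoxy}-4-methoxy-3,6-dimethylbenzoic acid F4. DCC in toluene lactonises F4 on the only phenol within reach (ortho to the ether oxygen) and gives 13.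

Step 5 (esterification of a hindered, electron-poor, doubly equivalent phenol). Conversion may be low or bis-acylation may dominate. Fallback, phenoxide acyl transfer instead of acylium chemistry, from 3 and 11 back to the route at 12: 3 is converted (acetone, TFAA, TFA, 0 °C to rt) into 7-methoxy-2,2,5,8-tetramethyl-4H-1,3-benzodioxin-4-one F1. The monosodium phenoxide of 11 (NaH 1.0 equiv, THF, then F1, 60 °C) opens F1 at the carbonyl with loss of acetone and gives 12 with the ring A phenol already free; only one phenoxide per molecule is present, which also curbs bis-acylation.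

**Further compounds**
F1 | step 5 | 7-methoxy-2,2,5,8-tetramethyl-4H-1,3-benzodioxin-4-one | COc1cc(C)c2C(=O)OC(C)(C)Oc2c1C
F2 | step 6 | tert-butyl 2-hydroxy-4-methoxy-3,6-dimethylbenzoate | CC(C)(C)OC(=O)c1c(C)cc(OC)c(C)c1O
F3 | step 6 | tert-butyl 2-{3-[(benzyloxy)methyl]-5-bromo-6-formyl-2,4-bis(methoxymethoxy)phenoxy}-4-methoxy-3,6-dimethylbenzoate | COc1cc(C)c(C(=O)OC(C)(C)C)c(Oc2c(C=O)c(Br)c(OCOC)c(COCc3ccccc3)c2OCOC)c1C
F4 | step 6 | 2-{3-[(benzyloxy)methyl]-5-bromo-6-formyl-2,4-dihydroxyphenoxy}-4-methoxy-3,6-dimethylbenzoic acid | COc1cc(C)c(C(=O)O)c(Oc2c(C=O)c(Br)c(O)c(COCc3ccccc3)c2O)c1C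
F5 | step 7 | rac-5-[(benzyloxy)methyl]-1,4-dihydroxy-10-methoxy-8,11-dimethyl-1H,7H-2,6,12-trioxabenzo[5,6]cyclohepta[1,2-e]indene-3,7-dione | COc1cc(C)c2c(c1C)Oc1c(c(COCc4ccccc4)c(O)c3c1C(O)OC3=O)OC2=O
F6 | step 7 | (1R)-5-[(benzyloxy)methyl]-4-hydroxy-10-methoxy-8,11-dimethyl-1-[(1S)-1-phenylethoxy]-1H,7H-2,6,12-trioxabenzo[5,6]cyclohepta[1,2-e]indene-3,7-dione | COc1cc(C)c2c(c1C)Oc1c(c(COCc4ccccc4)c(O)c3c1[C@H](O[C@@H](C)c4ccccc4)OC3=O)OC2=O
F7 | step 7 | (1S)-5-[(benzyloxy)methyl]-4-hydroxy-10-methoxy-8,11-dimethyl-1-[(1S)-1-phenylethoxy]-1H,7H-2,6,12-trioxabenzo[5,6]cyclohepta[1,2-e]indene-3,7-dione | COc1cc(C)c2c(c1C)Oc1c(c(COCc4ccccc4)c(O)c3c1[C@@H](O[C@@H](C)c4ccccc4)OC3=O)OC2=O
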